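The data were generated by integration for an exercise; scatter was added.

Set the noon run beside the autumn run: noon holds half the G on the same J, and by 49 min its E stands lower, at 0.0457 M against 0.0820 M. What you should watch, though, is how the noon run slows. It gains 0.0155 M in its first 7.0 min but 0.00140 M in its last 7.00 min, while J has fallen from 0.120 M to just 0.0743 M. A rate constant acting on that J does not give such a stall, so I take it that G is lost as E is made.

| flask | J | G | time |
|---|---|---|---|
| autumn | 0.120 M | 0.00120 M |  |
| spring | 0.0600 M | 0.00120 M |  |
| noon | 0.120 M | 6.00 × 10⁻⁴ M |  |
| dawn | 0.120 M | 1.80 × 10⁻⁴ M | 49 min |

- autumn run (time / min: [E] / M): 7.0: 0.0289; 14: 0.0464; 21: 0.0560; 28: 0.0670; 35: 0.0717; 42: 0.0775; 49: 0.0820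
- spring run (time / min: [E] / M): 7.0: 0.0147; 14: 0.0292; 21: 0.0358; 28: 0.0398; 35: 0.0428; 42: 0.0480; 49: 0.0508
- noon run (time / min: [E] / M): 7.0: 0.0155; 14: 0.0237; 21: 0.0324; 28: 0.0368; 35: 0.0416; 42: 0.0443; 49: 0.0457

(standard deviation of a reading: 0.001 M)

- Overall: J -> E, with G as catalyst.
- Constant volume, constant temperature.
- Readings of a species count what is bound in complexes too.
- An order is taken over about fifteen percent of the charge, up and down.

* apparent order in [J] of the starting rate, round the charge of the autumn run (the rate where two percent of its J have turned into E) (one fixed amount of E, the same in the runs compared)
* apparent order in [G] of the starting rate, round the charge of the autumn run (the rate where two percent of its J have turned into E)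
* the spring run starts with 0.0600 M less of J than the autumn run, and with no E. Compared where both hold the same amount of J, once fifteen percent of what the spring run was charged with has turned into E, is the spring run faster, slower or alike (within a tenth)?
* E in the dawn run at 49 min, as a share of the J charged

Suppose each G lasts a fixed number of turns, so that a flask closes on a ceiling of E. If it closes by a steady fraction, gains over equal time gaps stand in a fixed ratio. The noon run gains 0.0213 M from 7.0 min to 28 min, then 0.00890 M over the next 21.0 min. The gains still to come add up to the square of the later gain over the difference of the two, which puts the noon ceiling at 0.0521 M. Dividing by the G charged gives a reading of 86.8. This is E made per G charged before the catalyst stops, the catalyst allowance, or turnover number.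

The rate is then a constant times J times the live G, which is the G charged minus E over the allowance. In the dawn run the ceiling is the allowance times its G, 0.0156 M, just 13.0 % of its J. J in the dawn run therefore stays near its charge, the rate is close to pseudo-first-order in the distance to the ceiling, and it integrates to E = ceiling × (1 − exp(−λt)). Here λ is the constant times J over the allowance, so in this picture it does not depend on G. The noon gains give λ = 0.0416 min⁻¹ at about 0.0832 M of J. Taking λ in proportion to J, the dawn run's 0.112 M gives 0.0560 min⁻¹. My own reckoning for 49 min is then 12.2 % of the J charged.

The forecast holds the same picture “the catalyst dies by turnover”, with an allowance of 90 against my 86.8. It gives 12 %, between 10 % and 14.5 %. For the orders in J and G it gives 1 and 1, and it calls the spring run faster.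

The dawn run gives 12.1 %, which is 93.0 % of my ceiling. The order in J is 0.70, below the forecast's 1; the order in G is 1.0, and the spring run is faster.

    G + J ⇌ GJ, settled at all times (3.930 M⁻¹)
    GJ → E + G (12.96 min⁻¹)
    GJ → Jy + J (0.1404 min⁻¹)

Now put the allowance on the autumn run, whose ceiling comes to 0.104 M; the spring run has the same G. Where the two hold equal J, the spring run has made 0.00900 M of E and the autumn run 0.0690 M. That leaves the spring run 0.0950 M under the ceiling and the autumn run 0.0350 M, a ratio of 2.71. Taken over the autumn rate at that point, the rate in the spring run comes to 2.4.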